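## Retrosynthetic overview

1. Numbering: C1 (CH2OH) to C20 (terminal =CH2), spiro carbon C11, ring oxygens O7 (on C7) and O14 (on C14). Late disconnections: C17–C18 (allyl cuprate on a C16–C17 epoxide made from a 16,17-diol), C3=C4 (Z-selective cross-metathesis), C5–C6 (chelation-controlled allylation of a C6 aldehyde).
2. Feature on which the strategy rests: the six-membered ring O7–C7–C8–C9–C10–C11 is the [4+2] adduct of the 1-oxadiene O7=C7–C8=C9 (methyl 3-methyl-2-oxobut-3-enoate, carrying the C8 methyl and C6 as ester) with the exocyclic enol ether C10=C11 of the oxolane O14–C11–C12–C13–C14. The cycloaddition forms C9–C10 and O7–C11 and creates the spiro centre.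
3. Stereochemical relay: C16 (chiral pool) and C14 (Brown allylation) → C11 (catalyst-controlled cycloaddition) → C8 (hydrogenation anti to axial O14) → C7 (epimerisation to equatorial) → C6 (chelation control).
4. Ring order: the oxolane first (γ-lactone, then Petasis methylenation), the six-membered ring second, formed directly as the spiroketal.

Key step: step 7

Remarks on the chemistry (assumptions):
- In the spiro names C2 = C14, C5 = C11, C7 and C8 keep their numbers.
- The sense of induction in step 7 is assigned from the square-planar Cu(II)–(S,S)-t-Bu-box chelate model with the ring oxygen O14 endo; the (R,R)-ligand is the direct substitute should the exo mode prevail.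
- In intermediate 5 the C14 hydroxyl is drawn unborylated; any O–B bond formed is cleaved in the same oxidative work-up.

## Route

Step 1
Reactants: 1 2-[(4R)-2,2-dimethyl-1,3-dioxolan-4-yl]ethan-1-ol
Product: 2 2-[(4R)-2,2-dimethyl-1,3-dioxolan-4-yl]acetaldehyde
Conditions: TEMPO (10 mol%), PhI(OAc)2 (1.1 equiv), CH2Cl2, rt; used crude
Reagents that add atoms: none
Why: TEMPO/PhI(OAc)2 oxidation stops a primary alcohol at the aldehyde under near-neutral conditions that leave the acetonide and the C16 centre untouched.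

Step 2
Reactants: 2 2-[(4R)-2,2-dimethyl-1,3-dioxolan-4-yl]acetaldehyde
Product: 4 (2S)-1-[(4R)-2,2-dimethyl-1,3-dioxolan-4-yl]pent-4-en-2-ol, via borinate ester 3 (not isolated)
Conditions: B-allylbis(isopinocampheyl)borane from (+)-α-pinene, Et2O, −78 °C; then NaOH, H2O2, 0 °C → rt
Reagents that add atoms: B-allylbis(isopinocampheyl)borane derived from (+)-α-pinene, C=CCB([C@@H]1C[C@@H]2C[C@H]([C@H]1C)C2(C)C)[C@@H]1C[C@@H]2C[C@H]([C@H]1C)C2(C)C
Why: Brown asymmetric allylboration, in which the (+)-α-pinene-derived reagent delivers allyl to the Si face of the aldehyde through a chair transition state under reagent control, should set C14 as S (1,3-anti to the C16 oxygen).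

Step 3
Reactants: 4 (2S)-1-[(4R)-2,2-dimethyl-1,3-dioxolan-4-yl]pent-4-en-2-ol
Product: 6 (4S)-5-[(4R)-2,2-dimethyl-1,3-dioxolan-4-yl]pentane-1,4-diol, via alkylborane 5 (not isolated)
Conditions: 9-BBN (2.2 equiv), THF, 0 °C → rt; then NaOH, H2O2, 0 °C
Reagents that add atoms: hydrogen peroxide, OO
Why: Anti-Markovnikov hydroboration–oxidation with 9-BBN places the hydroxyl on the terminal carbon C11 and creates no stereocentre.

Step 4
Reactants: 6 (4S)-5-[(4R)-2,2-dimethyl-1,3-dioxolan-4-yl]pentane-1,4-diol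
Product: 9 (5S)-5-{[(4R)-2,2-dimethyl-1,3-dioxolan-4-yl]methyl}oxolan-2-one, via hydroxy aldehyde 7 (not isolated), via lactol 8 (not isolated)
Conditions: TEMPO (20 mol%), PhI(OAc)2 (2.5 equiv), CH2Cl2, rt
Reagents that add atoms: none
Why: TEMPO-mediated oxidative lactonisation oxidises the primary alcohol selectively, the aldehyde closes with the C14 hydroxyl to the five-membered lactol and is oxidised on to the γ-lactone without touching C14.

Step 5
Reactants: 9 (5S)-5-{[(4R)-2,2-dimethyl-1,3-dioxolan-4-yl]methyl}oxolan-2-one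
Product: 10 (4R)-2,2-dimethyl-4-{[(2S)-5-methylideneoxolan-2-yl]methyl}-1,3-dioxolane
Conditions: Cp2TiMe2 (2 equiv), toluene, 70 °C, dark; filtration through basic alumina (hexane, 1% Et3N); used at once
Reagents that add atoms: dimethyltitanocene, C[Ti](C)(C1C=CC=C1)C1C=CC=C1
Why: Petasis methylenation of the lactone carbonyl by thermally generated Cp2Ti=CH2 gives the exocyclic enol ether under non-acidic conditions, so the C10=C11 double bond should stay exocyclic.

Step 6
Reactants: 11 isopropenylmagnesium bromide; 12 dimethyl oxalate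
Product: 14 methyl 3-methyl-2-oxobut-3-enoate, via magnesium hemiketal 13 (not isolated)
Conditions: 12 (2 equiv), THF/Et2O, −78 °C, slow addition of 11; AcOH then aq. NH4Cl at −78 °C; used freshly
Reagents that add atoms: none
Why: Mono-addition of a Grignard reagent to an oxalate diester at −78 °C stops at the chelated tetrahedral magnesium hemiketal, which collapses to the α-keto ester only on the cold acidic quench.

Step 7
Reactants: 14 methyl 3-methyl-2-oxobut-3-enoate; 10 (4R)-2,2-dimethyl-4-{[(2S)-5-methylideneoxolan-2-yl]methyl}-1,3-dioxolane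
Product: 15 methyl (2S,5S)-2-{[(4R)-2,2-dimethyl-1,3-dioxolan-4-yl]methyl}-8-methyl-1,6-dioxaspiro[4.5]dec-7-ene-7-carboxylate
Conditions: [Cu((S,S)-t-Bu-box)](OTf)2 (10 mol%), 3 Å MS, THF, −78 → −40 °C; 14 (1.5 equiv), 10 added last and slowly; Et3N quench at −78 °C
Reagents that add atoms: none
Why: Inverse-electron-demand hetero-Diels–Alder reaction: the Cu(II)–bis(oxazoline) complex chelates the 1,2-dicarbonyl unit of 14 and lowers the LUMO of the s-cis oxadiene O7=C7–C8=C9, and the electron-rich enol ether adds in a concerted, asynchronous [4+2] in which nucleophilic C10 bonds to C9 ahead of O7–C11. The closest known reactions are the Cu(II)-box-catalysed cycloadditions of β,γ-unsaturated α-keto esters with enol ethers and the hetero-Diels–Alder spiroannulations of 2-methylene oxacycles with unsaturated carbonyl compounds. The six-membered ring O7–C7–C8–C9–C10–C11 is closed by the intermolecular cycloaddition itself, both new bonds forming suprafacially on one face of the enol ether, so the ring arises directly as the spiroketal on the existing oxolane. The one new stereocentre, C11, is set by the catalyst: in the square-planar chelate the tert-butyl group next to the ketone oxygen blocks one face of the oxadiene, and approach of 10 to the open face with ring oxygen O14 endo should give 11S (C5 of the spiro system). The step needs regioselectivity (secured by the polarised termini, C10 nucleophilic and the unsubstituted C9 electrophilic), periselectivity over carbonyl-ene addition and over isomerisation of 10 to the endocyclic enol ether (secured by low temperature, molecular sieves and adding 10 last), and facial selectivity at C11 against a small opposing bias of the C14 side chain, which the catalyst has to override.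

Step 8
Reactants: 15 methyl (2S,5S)-2-{[(4R)-2,2-dimethyl-1,3-dioxolan-4-yl]methyl}-8-methyl-1,6-dioxaspiro[4.5]dec-7-ene-7-carboxylate
Product: 16 methyl (2S,5S,7S,8R)-2-{[(4R)-2,2-dimethyl-1,3-dioxolan-4-yl]methyl}-8-methyl-1,6-dioxaspiro[4.5]decane-7-carboxylate
Conditions: H2 (3 atm), 10% Pd/C, EtOAc, rt
Reagents that add atoms: none
Why: Heterogeneous catalytic hydrogenation should deliver both hydrogens syn to the face of the C7=C8 double bond opposite the pseudo-axial (anomerically preferred) C11–O14 bond, setting C8 as R and C7 as S (ester cis to the methyl group).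

Step 9
Reactants: 16 methyl (2S,5S,7S,8R)-2-{[(4R)-2,2-dimethyl-1,3-dioxolan-4-yl]methyl}-8-methyl-1,6-dioxaspiro[4.5]decane-7-carboxylate
Product: 17 methyl (2S,5S,7R,8R)-2-{[(4R)-2,2-dimethyl-1,3-dioxolan-4-yl]methyl}-8-methyl-1,6-dioxaspiro[4.5]decane-7-carboxylate
Conditions: NaOMe (0.3 equiv), MeOH, rt → 40 °C
Reagents that add atoms: none
Why: Base-mediated epimerisation through the ester enolate moves the C7 ester from the axial position (syn-axial to O14) to the equatorial one, giving the thermodynamically preferred 7R isomer with methyl and ester trans-diequatorial and O14 axial.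

Step 10
Reactants: 17 methyl (2S,5S,7R,8R)-2-{[(4R)-2,2-dimethyl-1,3-dioxolan-4-yl]methyl}-8-methyl-1,6-dioxaspiro[4.5]decane-7-carboxylate
Product: 19 (2S,5S,7R,8R)-2-{[(4R)-2,2-dimethyl-1,3-dioxolan-4-yl]methyl}-8-methyl-1,6-dioxaspiro[4.5]decane-7-carbaldehyde, via aluminium hemiacetal 18 (not isolated)
Conditions: DIBAL-H (1.1 equiv), CH2Cl2, −78 °C; MeOH, then aq. Rochelle salt; used crude
Reagents that add atoms: none
Why: DIBAL-H partial reduction of an α-alkoxy ester gives a chelated aluminium hemiacetal that is stable at −78 °C and releases the aldehyde only on work-up, so over-reduction is avoided and the equatorial C7 centre is kept.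

Step 11
Reactants: 19 (2S,5S,7R,8R)-2-{[(4R)-2,2-dimethyl-1,3-dioxolan-4-yl]methyl}-8-methyl-1,6-dioxaspiro[4.5]decane-7-carbaldehyde
Product: 20 (1R)-1-[(2S,5S,7R,8R)-2-{[(4R)-2,2-dimethyl-1,3-dioxolan-4-yl]methyl}-8-methyl-1,6-dioxaspiro[4.5]decan-7-yl]but-3-en-1-ol
Conditions: MgBr2·OEt2 (3 equiv), allylSnBu3 (2 equiv), CH2Cl2, −78 → −20 °C
Reagents that add atoms: allyltributylstannane, C=CC[Sn](CCCC)(CCCC)CCCC
Why: Keck-type chelation-controlled allylation, in which MgBr2 bridges the aldehyde oxygen and ring oxygen O7 and the stannane attacks the chelate from the side of C7–H, anti to C8, should set C6 as R (Cram-chelate product).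

Step 12
Reactants: 20 (1R)-1-[(2S,5S,7R,8R)-2-{[(4R)-2,2-dimethyl-1,3-dioxolan-4-yl]methyl}-8-methyl-1,6-dioxaspiro[4.5]decan-7-yl]but-3-en-1-ol
Product: 21 tert-butyldimethylsilyl ether of 20 (C6–OTBS)
Conditions: TBSOTf, 2,6-lutidine, CH2Cl2, −78 → 0 °C
Reagents that add atoms: tert-butyldimethylsilyl triflate, CC(C)(C)[Si](C)(C)OS(=O)(=O)C(F)(F)F
Why: Silylation with TBSOTf/2,6-lutidine protects the hindered secondary C6 hydroxyl, which blocks later acid-induced reorganisation of the spiroketal into the 6,8-dioxabicyclo[3.2.1]octane isomer through O6.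

Step 13
Reactants: 22 but-3-en-1-ol
Product: 23 tert-butyl(but-3-en-1-yloxy)diphenylsilane
Conditions: TBDPSCl, imidazole, CH2Cl2, rt
Reagents that add atoms: tert-butyldiphenylsilyl chloride, CC(C)(C)[Si](Cl)(c1ccccc1)c1ccccc1
Why: Standard silylation of a primary alcohol gives the acid-stable C1–C3 cross-metathesis partner.

Step 14
Reactants: 21 tert-butyldimethylsilyl ether of 20; 23 tert-butyl(but-3-en-1-yloxy)diphenylsilane
Product: 24 tert-butyl{[(3Z,6R)-6-[(tert-butyldimethylsilyl)oxy]-6-[(2S,5S,7R,8R)-2-{[(4R)-2,2-dimethyl-1,3-dioxolan-4-yl]methyl}-8-methyl-1,6-dioxaspiro[4.5]decan-7-yl]hex-3-en-1-yl]oxy}diphenylsilane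
Conditions: cyclometalated Ru–NHC nitrato Z-selective metathesis catalyst (5–10 mol%), 23 (5 equiv), THF, 35 °C, static vacuum
Reagents that add atoms: none
Why: Z-selective olefin cross-metathesis joins the two terminal alkenes with loss of ethylene, the side-bound metallacycle of the cyclometalated catalyst forcing both substituents syn and hence the 3Z double bond.

Step 15
Reactants: 24 bis-silyl ether acetonide (see step 14)
Product: 25 (2R)-3-[(2S,5S,7R,8R)-7-{(1R,3Z)-1-[(tert-butyldimethylsilyl)oxy]-6-[(tert-butyldiphenylsilyl)oxy]hex-3-en-1-yl}-8-methyl-1,6-dioxaspiro[4.5]decan-2-yl]propane-1,2-diol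
Conditions: AcOH/H2O (4:1), rt
Reagents that add atoms: none
Why: Acid-catalysed hydrolysis of the terminal isopropylidene acetal is faster than cleavage of the secondary TBS and primary TBDPS ethers, and the spiroketal already has its thermodynamic configuration (O14 axial, C7 and C8 substituents equatorial), so C11 should not be lost.

Step 16
Reactants: 25 16,17-diol (see step 15)
Product: 26 17-O-(4-toluenesulfonyl) derivative of 25 (primary tosylate, C16–OH free)
Conditions: Bu2SnO (5 mol%), TsCl (1.05 equiv), Et3N, CH2Cl2, 0 °C → rt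
Reagents that add atoms: 4-toluenesulfonyl chloride, Cc1ccc(cc1)S(Cl)(=O)=O
Why: Tin-acetal-catalysed regioselective sulfonylation of a 1,2-diol tosylates only the primary C17 hydroxyl.

Step 17
Reactants: 26 17-O-tosylate (see step 16)
Product: 28 1-O-tert-butyldiphenylsilyl-6-O-tert-butyldimethylsilyl attenol A, via epoxide 27 (not isolated)
Conditions: allylMgCl (4 equiv), CuI (10 mol%), THF, −40 → 0 °C; aq. NH4Cl
Reagents that add atoms: allylmagnesium chloride, C=CC[Mg]Cl
Why: The first equivalent of Grignard reagent deprotonates the C16 hydroxyl, the alkoxide closes by intramolecular SN2 to the terminal epoxide, and copper-catalysed allyl transfer opens it at the unhindered C17, so C16 is never touched and ends as S.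

Step 18
Reactants: 28 1-O-tert-butyldiphenylsilyl-6-O-tert-butyldimethylsilyl attenol A
Product: 29 attenol A, (3Z,6R)-6-[(2S,5S,7R,8R)-2-[(2S)-2-hydroxyhex-5-en-1-yl]-8-methyl-1,6-dioxaspiro[4.5]decan-7-yl]hex-3-ene-1,6-diol
Conditions: TBAF (4 equiv), THF, rt → 40 °C
Reagents that add atoms: none
Why: Fluoride-mediated desilylation removes both silyl ethers under non-acidic conditions, which avoids equilibration of attenol A with its bicyclic ketal isomer.

## Compound list

1 | 2-[(4R)-2,2-dimethyl-1,3-dioxolan-4-yl]ethan-1-ol | CC1(C)OC[C@H](O1)CCO | starting material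
2 | 2-[(4R)-2,2-dimethyl-1,3-dioxolan-4-yl]acetaldehyde | CC1(C)OC[C@H](O1)CC=O | intermediate
3 | bis(isopinocampheyl)borinate ester of 4 | CC1(C)OC[C@H](O1)C[C@@H](OB([C@@H]1C[C@@H]2C[C@H]([C@H]1C)C2(C)C)[C@@H]1C[C@@H]2C[C@H]([C@H]1C)C2(C)C)CC=C | intermediate (not isolated)
4 | (2S)-1-[(4R)-2,2-dimethyl-1,3-dioxolan-4-yl]pent-4-en-2-ol | CC1(C)OC[C@H](O1)C[C@@H](O)CC=C | intermediate
5 | B-alkyl-9-borabicyclo[3.3.1]nonane adduct of 4 (boron on C11) | CC1(C)OC[C@H](O1)C[C@@H](O)CCCB1C2CCCC1CCC2 | intermediate (not isolated)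
6 | (4S)-5-[(4R)-2,2-dimethyl-1,3-dioxolan-4-yl]pentane-1,4-diol | CC1(C)OC[C@H](O1)C[C@@H](O)CCCO | intermediate
7 | (4S)-5-[(4R)-2,2-dimethyl-1,3-dioxolan-4-yl]-4-hydroxypentanal | CC1(C)OC[C@H](O1)C[C@@H](O)CCC=O | intermediate (not isolated)
8 | (5S)-5-{[(4R)-2,2-dimethyl-1,3-dioxolan-4-yl]methyl}oxolan-2-ol (both anomers) | CC1(C)OC[C@H](O1)C[C@@H]1CCC(O)O1 | intermediate (not isolated)
9 | (5S)-5-{[(4R)-2,2-dimethyl-1,3-dioxolan-4-yl]methyl}oxolan-2-one | CC1(C)OC[C@H](O1)C[C@@H]1CCC(=O)O1 | intermediate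
10 | (4R)-2,2-dimethyl-4-{[(2S)-5-methylideneoxolan-2-yl]methyl}-1,3-dioxolane | CC1(C)OC[C@H](O1)C[C@@H]1CCC(=C)O1 | intermediate
11 | isopropenylmagnesium bromide | C=C(C)[Mg]Br | starting material
12 | dimethyl oxalate | COC(=O)C(=O)OC | starting material
13 | methyl 2-(bromomagnesiooxy)-2-methoxy-3-methylbut-3-enoate | C=C(C)C(OC)(O[Mg]Br)C(=O)OC | intermediate (not isolated)
14 | methyl 3-methyl-2-oxobut-3-enoate | C=C(C)C(=O)C(=O)OC | intermediate
15 | methyl (2S,5S)-2-{[(4R)-2,2-dimethyl-1,3-dioxolan-4-yl]methyl}-8-methyl-1,6-dioxaspiro[4.5]dec-7-ene-7-carboxylate | CC1(C)OC[C@H](O1)C[C@@H]1CC[C@@]2(CCC(C)=C(C(=O)OC)O2)O1 | intermediate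
16 | methyl (2S,5S,7S,8R)-2-{[(4R)-2,2-dimethyl-1,3-dioxolan-4-yl]methyl}-8-methyl-1,6-dioxaspiro[4.5]decane-7-carboxylate | CC1(C)OC[C@H](O1)C[C@@H]1CC[C@@]2(CC[C@@H](C)[C@@H](C(=O)OC)O2)O1 | intermediate
17 | methyl (2S,5S,7R,8R)-2-{[(4R)-2,2-dimethyl-1,3-dioxolan-4-yl]methyl}-8-methyl-1,6-dioxaspiro[4.5]decane-7-carboxylate | CC1(C)OC[C@H](O1)C[C@@H]1CC[C@@]2(CC[C@@H](C)[C@H](C(=O)OC)O2)O1 | intermediate
18 | diisobutylaluminium hemiacetal of 17 | CC1(C)OC[C@H](O1)C[C@@H]1CC[C@@]2(CC[C@@H](C)[C@H](C(OC)O[Al](CC(C)C)CC(C)C)O2)O1 | intermediate (not isolated)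
19 | (2S,5S,7R,8R)-2-{[(4R)-2,2-dimethyl-1,3-dioxolan-4-yl]methyl}-8-methyl-1,6-dioxaspiro[4.5]decane-7-carbaldehyde | CC1(C)OC[C@H](O1)C[C@@H]1CC[C@@]2(CC[C@@H](C)[C@H](C=O)O2)O1 | intermediate
20 | (1R)-1-[(2S,5S,7R,8R)-2-{[(4R)-2,2-dimethyl-1,3-dioxolan-4-yl]methyl}-8-methyl-1,6-dioxaspiro[4.5]decan-7-yl]but-3-en-1-ol | CC1(C)OC[C@H](O1)C[C@@H]1CC[C@@]2(CC[C@@H](C)[C@H]([C@H](O)CC=C)O2)O1 | intermediate
21 | tert-butyldimethylsilyl ether of 20 | CC1(C)OC[C@H](O1)C[C@@H]1CC[C@@]2(CC[C@@H](C)[C@H]([C@H](O[Si](C)(C)C(C)(C)C)CC=C)O2)O1 | intermediate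
22 | but-3-en-1-ol | C=CCCO | starting material
23 | tert-butyl(but-3-en-1-yloxy)diphenylsilane | C=CCCO[Si](c1ccccc1)(c1ccccc1)C(C)(C)C | intermediate
24 | (3Z,6R)-hexenyl bis-silyl ether with C16/C17 acetonide (product of step 14) | CC1(C)OC[C@H](O1)C[C@@H]1CC[C@@]2(CC[C@@H](C)[C@H]([C@H](O[Si](C)(C)C(C)(C)C)C/C=C\CCO[Si](c3ccccc3)(c3ccccc3)C(C)(C)C)O2)O1 | intermediate
25 | (16R)-16,17-diol (product of step 15) | OC[C@H](O)C[C@@H]1CC[C@@]2(CC[C@@H](C)[C@H]([C@H](O[Si](C)(C)C(C)(C)C)C/C=C\CCO[Si](c3ccccc3)(c3ccccc3)C(C)(C)C)O2)O1 | intermediate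
26 | 17-O-tosylate of 25 | Cc1ccc(cc1)S(=O)(=O)OC[C@H](O)C[C@@H]1CC[C@@]2(CC[C@@H](C)[C@H]([C@H](O[Si](C)(C)C(C)(C)C)C/C=C\CCO[Si](c3ccccc3)(c3ccccc3)C(C)(C)C)O2)O1 | intermediate
27 | (16R)-16,17-epoxide [(2R)-oxiran-2-ylmethyl on C14] | O1C[C@H]1C[C@@H]1CC[C@@]2(CC[C@@H](C)[C@H]([C@H](O[Si](C)(C)C(C)(C)C)C/C=C\CCO[Si](c3ccccc3)(c3ccccc3)C(C)(C)C)O2)O1 | intermediate (not isolated)
28 | 1-O-tert-butyldiphenylsilyl-6-O-tert-butyldimethylsilyl attenol A | C=CCCC[C@H](O)C[C@@H]1CC[C@@]2(CC[C@@H](C)[C@H]([C@H](O[Si](C)(C)C(C)(C)C)C/C=C\CCO[Si](c3ccccc3)(c3ccccc3)C(C)(C)C)O2)O1 | intermediate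
29 | attenol A | C=CCCC[C@H](O)C[C@@H]1CC[C@@]2(CC[C@@H](C)[C@H]([C@H](O)C/C=C\CCO)O2)O1 | target

## Step count and risks

Total step count: 18. Longest linear sequence: 16 steps (1 → 29 through steps 1–5, 7–12 and 14–18).

Steps most likely to fail:

1. Step 7. Two processes threaten it. The exocyclic enol ether may isomerise to the endocyclic 2-methyl-4,5-dihydrofuran (or react by carbonyl-ene addition) faster than it cycloadds. The catalyst may also fail to override the substrate: the required adduct has O7 cis to the C14 side chain on the oxolane, so the oxadiene must bond to the more hindered face, and poor facial selectivity at C11 cannot be repaired later because C8 and C7 are relayed from it. The fallback sets out from lactone 9 and returns at aldehyde 19, closing the spiroketal under thermodynamic control with C7 and C8 set beforehand. (S)-But-3-yn-2-ol is mesylated to (S)-but-3-yn-2-yl methanesulfonate F1. F1 is converted with Pd(OAc)2/PPh3 and Et2Zn into the allenylzinc reagent and added to (tert-butyldimethylsilyloxy)acetaldehyde (Marshall propargylation) to give the anti homopropargylic alcohol (2R,3R)-1-[(tert-butyldimethylsilyl)oxy]-3-methylpent-4-yn-2-ol F2, which carries C6–C10. Neutral benzylation (2-benzyloxy-1-methylpyridinium triflate, MgO) gives the benzyl ether F3. Its lithium acetylide (n-BuLi, THF, −78 °C) opens lactone 9 to the hydroxy ynone F4. Hydrogenation over Pd/C saturates the alkyne and removes the benzyl group to give the dihydroxy ketone F5. PPTS in CH2Cl2 should close F5 to the spiroketal silyl ether F6, with O14 axial and the C7 and C8 substituents equatorial, that is, the C11 configuration of 17; the C6 oxygen stays silylated so that no bicyclic ketal can form. TBAF gives the primary alcohol F7, and Dess–Martin oxidation returns to aldehyde 19.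

2. Step 8. The tetrasubstituted, captodative C7=C8 bond may reduce slowly, and the two faces differ only by axial O14 against equatorial C12, so facial discrimination may be low (or reversed if O14 anchors the substrate to the metal surface). The fallback sets out from 15 and returns at 16, replacing substrate control by catalyst control. Saponification (LiOH, THF/H2O) gives the carboxylic acid F8. Homogeneous hydrogenation of its carboxylate with a chiral Ru(II)–diphosphine catalyst (Ru(OAc)2(H8-BINAP), H2, MeOH, Et3N) gives the cis acid F9; the carboxylate binds the metal and the ligand selects the face, and the ligand antipode that reinforces addition anti to O14 is chosen from a test pair. Esterification with TMSCHN2 returns to 16.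

3. Step 14. The hindered homoallylic silyl ether may convert slowly, the partner homodimerises, and secondary metathesis may erode the Z geometry. The fallback sets out from 21 and returns at 24, building the Z-alkene by carbonyl olefination. Ozonolysis (O3, CH2Cl2, −78 °C; PPh3) gives the β-silyloxy aldehyde F10. Salt-free Wittig reaction with the ylide from [3-(tert-butyldiphenylsilyloxy)propyl]triphenylphosphonium bromide and NaHMDS (THF, −78 °C) should give the 3Z alkene 24 directly.

## Further compounds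

F1 | step 7 | (S)-but-3-yn-2-yl methanesulfonate | C#C[C@H](C)OS(C)(=O)=O
F2 | step 7 | (2R,3R)-1-[(tert-butyldimethylsilyl)oxy]-3-methylpent-4-yn-2-ol | C#C[C@@H](C)[C@@H](O)CO[Si](C)(C)C(C)(C)C
F3 | step 7 | benzyl ether of F2 | C#C[C@@H](C)[C@@H](OCc1ccccc1)CO[Si](C)(C)C(C)(C)C
F4 | step 7 | hydroxy ynone from F3 and lactone 9 | CC1(C)OC[C@H](O1)C[C@@H](O)CCC(=O)C#C[C@@H](C)[C@@H](OCc1ccccc1)CO[Si](C)(C)C(C)(C)C
F5 | step 7 | saturated dihydroxy ketone | CC1(C)OC[C@H](O1)C[C@@H](O)CCC(=O)CC[C@@H](C)[C@@H](O)CO[Si](C)(C)C(C)(C)C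
F6 | step 7 | (2S,5S,7R,8R)-spiroketal with C6 as CH2OTBS | CC1(C)OC[C@H](O1)C[C@@H]1CC[C@@]2(CC[C@@H](C)[C@H](CO[Si](C)(C)C(C)(C)C)O2)O1
F7 | step 7 | (2S,5S,7R,8R)-spiroketal with C6 as CH2OH | CC1(C)OC[C@H](O1)C[C@@H]1CC[C@@]2(CC[C@@H](C)[C@H](CO)O2)O1
F8 | step 8 | (2S,5S)-2-{[(4R)-2,2-dimethyl-1,3-dioxolan-4-yl]methyl}-8-methyl-1,6-dioxaspiro[4.5]dec-7-ene-7-carboxylic acid | CC1(C)OC[C@H](O1)C[C@@H]1CC[C@@]2(CCC(C)=C(C(=O)O)O2)O1
F9 | step 8 | (2S,5S,7S,8R)-2-{[(4R)-2,2-dimethyl-1,3-dioxolan-4-yl]methyl}-8-methyl-1,6-dioxaspiro[4.5]decane-7-carboxylic acid | CC1(C)OC[C@H](O1)C[C@@H]1CC[C@@]2(CC[C@@H](C)[C@@H](C(=O)O)O2)O1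
F10 | step 14 | (3R)-3-[(tert-butyldimethylsilyl)oxy]-3-[(2S,5S,7R,8R)-2-{[(4R)-2,2-dimethyl-1,3-dioxolan-4-yl]methyl}-8-methyl-1,6-dioxaspiro[4.5]decan-7-yl]propanal | CC1(C)OC[C@H](O1)C[C@@H]1CC[C@@]2(CC[C@@H](C)[C@H]([C@H](O[Si](C)(C)C(C)(C)C)CC=O)O2)O1
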